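**Retrosynthetic overview**
1. The last step closes the ten-membered ring and the butenolide together: intramolecular Ni/Cr alkenylation (C7–C8) of a (Z)-enal by a (Z)-β-triflyloxy enoate, then lactonisation.
2. The enoate arm comes from a C8 aldehyde by Roskamp homologation; the C13 ketone and C14 acetate come from a cyclohexa-1,3-diene by carbinol-directed epoxidation and DMSO oxidative opening.
3. Key disconnection C1–C2: enantiotopos-selective carbonyl allylation by a meso cyclohexa-2,5-dienyl titanium TADDOLate; one C–C bond sets C1 (quaternary) and C2 and makes C10 stereogenic.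
4. The meso diene comes from a xylene feedstock by Birch reduction and pentadienyl-anion alkylation; the aldehyde partner is a monoterpene-derived (Z)-alkene carrying C2–C7.
5. Ring order: six-membered carbocycle first (all six carbons from the arene); ten-membered carbocycle and γ-lactone last, in one operation.

Assumption: positions are named by briarane numbering (C1 quaternary ring-fusion carbon, C2 benzoate carbon, C5=C6 Z-alkene, C7 lactone carbinol, C8=C17 butenolide alkene, C9 methylene, C10 ring-fusion CH, C11=C12 enone alkene, C13 ketone, C14 acetate carbon); the given SMILES is read as (1R,2S,5Z,7R,10R,14S). TBS = tert-butyldimethylsilyl.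

**Step 1**
Reactants: 1 m-xylene
Product: 2 Birch diene 1,5-dimethylcyclohexa-1,4-diene
Conditions: Na, NH3 (l), EtOH, Et2O, −78 → −33 °C
Reagents that add atoms: none
Why: Birch reduction, in which the radical anion is protonated at the two unsubstituted para-related carbons so that both methyl groups stay on the alkenes; no stereocentre is formed.

**Step 2**
Reactants: 2 Birch diene 1,5-dimethylcyclohexa-1,4-diene; 3 (2-bromoethoxy)(tert-butyl)dimethylsilane
Product: 5 meso diene tert-butyl[2-(2,6-dimethylcyclohexa-2,5-dien-1-yl)ethoxy]dimethylsilane, via potassium dienide 4 (not isolated)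
Conditions: n-BuLi, KOt-Bu, THF, −78 → −50 °C (equilibration); then 3, −78 → 0 °C
Reagents that add atoms: none
Why: Metalation–alkylation of a Birch diene: under equilibrating superbase conditions the pentadienyl anion that keeps both methyl groups on its nodal carbons (deprotonation at C6, between the methylated alkene carbons) dominates and is alkylated by SN2 at its central carbon, giving the non-conjugated achiral diene in which C6 is only prochiral.

**Step 3**
Reactants: 6 nerol
Product: 7 neryl TBS ether tert-butyl{[(2Z)-3,7-dimethylocta-2,6-dien-1-yl]oxy}dimethylsilane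
Conditions: TBSCl, imidazole, CH2Cl2, 0 °C → rt
Reagents that add atoms: tert-butyldimethylsilyl chloride, C[Si](C)(Cl)C(C)(C)C
Why: Standard imidazole-mediated O-silylation of a primary allylic alcohol; the Z-alkene that will become C5=C6 is bought in and untouched.

**Step 4**
Reactants: 7 neryl TBS ether
Product: 9 aldehyde (4Z)-6-{[tert-butyl(dimethyl)silyl]oxy}-4-methylhex-4-enal, via epoxide 8 (not isolated)
Conditions: mCPBA, NaHCO3, CH2Cl2, −20 °C; then H5IO6, THF–H2O, 0 °C
Reagents that add atoms: 3-chloroperoxybenzoic acid, OOC(=O)c1cccc(Cl)c1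
Why: Chemoselective Prilezhaev epoxidation of the more electron-rich distal trisubstituted alkene (the proximal one is deactivated by the allylic oxygen), followed in the same flask by periodic acid epoxide hydrolysis and glycol cleavage; the Z-alkene is not involved and no stereocentre remains.

**Step 5 (key step)**
Reactants: 5 meso diene; 9 aldehyde
Product: 12 homoallylic alcohol (1S,4Z)-6-{[tert-butyl(dimethyl)silyl]oxy}-1-[(1R,6R)-6-(2-{[tert-butyl(dimethyl)silyl]oxy}ethyl)-1,5-dimethylcyclohexa-2,4-dien-1-yl]-4-methylhex-4-en-1-ol, via dienyllithium 10 (not isolated), via dienyltitanium TADDOLate 11 (not isolated)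
Conditions: s-BuLi, TMEDA, THF, −78 °C; CpTiCl[(4S,5S)-TADDOLate] (C36H33ClO4Ti), −78 °C; then 9, −78 °C; H2O
Reagents that add atoms: none
Why: Desymmetrising carbonyl allylation of a metalated cyclohexa-1,4-diene (Hafner–Duthaler-type allyltitanation): kinetic deprotonation of the unhindered bis-allylic CH2 gives a meso pentadienyl metal whose two enantiotopic methyl-bearing termini are told apart by the chiral titanium, which adds to the Re face of the aldehyde through a closed chair transition state (ring carbon C10 in the Z position, methyl in the E position) on the ring face anti to the C10 side chain, so that C1 (R, quaternary) and C2 (S) are set and C10 (R) becomes stereogenic in one bond formation; the (S,S)-ligand is chosen because the (R,R)-reagents of this class add to the Si face.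

**Step 6**
Reactants: 12 homoallylic alcohol
Product: 13 epoxy alcohol (12 with an oxirane across C13–C14 on the ring face that carries the C2 carbinol chain, trans to the C1 methyl)
Conditions: VO(acac)2 (5 mol%), t-BuOOH, CH2Cl2, 0 °C
Reagents that add atoms: tert-butyl hydroperoxide, CC(C)(C)OO
Why: Hydroxyl-directed vanadium-catalysed epoxidation, in which the homoallylic C2 hydroxyl binds vanadium and delivers oxygen to the near cis-disubstituted C13=C14 alkene on its own (α) face, setting the C14–O configuration; the two trisubstituted alkenes are only bishomoallylic and react more slowly.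

**Step 7**
Reactants: 13 epoxy alcohol
Product: 14 epoxy benzoate (C2 benzoate of 13)
Conditions: BzCl, Et3N, DMAP (cat.), CH2Cl2, 0 °C → rt
Reagents that add atoms: benzoyl chloride, O=C(Cl)c1ccccc1
Why: DMAP-catalysed acylation of the hindered secondary alcohol with retention at C2; it is placed after the epoxidation because the free hydroxyl was needed as the directing group.

**Step 8**
Reactants: 14 epoxy benzoate
Product: 17 acetoxy enone (1S,4Z)-1-[(1R,2S,6R)-2-acetoxy-6-(2-{[tert-butyl(dimethyl)silyl]oxy}ethyl)-1,5-dimethyl-3-oxocyclohex-4-en-1-yl]-6-{[tert-butyl(dimethyl)silyl]oxy}-4-methylhex-4-en-1-yl benzoate, via alkoxysulfonium betaine 15 (not isolated), via hydroxy enone 16 (not isolated)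
Conditions: DMSO (5 equiv), BF3·OEt2 (20 mol%), ClCH2CH2Cl, 45 °C; then Ac2O, pyridine, DMAP, 0 °C → rt
Reagents that add atoms: dimethyl sulfoxide, CS(C)=O; acetic anhydride, CC(=O)OC(C)=O
Why: Cohen–Tsuji DMSO oxidation of an epoxide (Kornblum-type): the Lewis-acid-activated vinyl epoxide is opened by DMSO at allylic C13 and the betaine collapses to the C13 enone and dimethyl sulfide, while the C14–O bond from step 6 is never broken and the resulting ketol is acetylated in the same flask.

**Step 9**
Reactants: 17 acetoxy enone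
Product: 19 dialdehyde (1S,4Z)-1-[(1R,2S,6R)-2-acetoxy-1,5-dimethyl-3-oxo-6-(2-oxoethyl)cyclohex-4-en-1-yl]-4-methyl-6-oxohex-4-en-1-yl benzoate, via diol 18 (not isolated)
Conditions: PhI(OAc)2 (2.5 equiv), TEMPO (20 mol%), Bi(OTf)3 (5 mol%), MeCN, H2O (2 equiv), rt
Reagents that add atoms: none
Why: One-pot oxidative desilylation, in which Bi(OTf)3-catalysed hydrolysis frees both primary alcohols and TEMPO/PhI(OAc)2 oxidises them to the saturated C8 aldehyde and the (Z)-enal without over-oxidation or Z/E isomerisation; no stereocentre is touched.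

**Step 10**
Reactants: 20 methyl 2-methyl-3-oxobutanoate
Product: 21 methyl 2-diazopropanoate
Conditions: 4-acetamidobenzenesulfonyl azide, DBU, MeCN, 0 °C → rt
Reagents that add atoms: 4-acetamidobenzenesulfonyl azide, CC(=O)Nc1ccc(cc1)S(=O)(=O)N=[N+]=[N-]
Why: Regitz deacylative diazo transfer, in which the triazoline adduct of the α-substituted β-keto ester fragments with transfer of the acetyl group to the sulfonamide nitrogen.

**Step 11**
Reactants: 19 dialdehyde; 21 methyl 2-diazopropanoate
Product: 22 keto ester (1S,4Z)-1-[(1R,2S,6R)-2-acetoxy-6-(4-methoxy-3-methyl-2,4-dioxobutyl)-1,5-dimethyl-3-oxocyclohex-4-en-1-yl]-4-methyl-6-oxohex-4-en-1-yl benzoate (mixture at the keto ester α-carbon)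
Conditions: Sc(OTf)3 (5 mol%), 21 (1.05 equiv), CH2Cl2, −40 → 0 °C
Reagents that add atoms: none
Why: Roskamp homologation, in which the Lewis-acid-activated saturated aldehyde (far more electrophilic than the conjugated enal or the enone) is attacked by the diazo carbon and a 1,2-hydride shift with loss of N2 gives the β-keto ester; its α-stereocentre is destroyed in the next step.

**Step 12**
Reactants: 22 keto ester
Product: 23 enol triflate (1S,4Z)-1-[(1R,2S,6R)-2-acetoxy-6-[(2Z)-4-methoxy-3-methyl-4-oxo-2-{[(trifluoromethyl)sulfonyl]oxy}but-2-en-1-yl]-1,5-dimethyl-3-oxocyclohex-4-en-1-yl]-4-methyl-6-oxohex-4-en-1-yl benzoate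
Conditions: NaH (1.0 equiv), THF, 0 °C; then PhNTf2, 0 °C → rt
Reagents that add atoms: N-phenylbis(trifluoromethanesulfonimide), FC(F)(F)S(=O)(=O)N(c1ccccc1)S(=O)(=O)C(F)(F)F
Why: O-Triflation of the chelated sodium (Z)-enolate gives the (Z)-enol triflate with OTf cis to the ester, as the later lactonisation needs; one equivalent of base touches only the β-dicarbonyl, and the only intramolecular trap (5-exo Michael addition to C11) would build two adjacent quaternary carbons and is slow.

**Step 13**
Reactants: 23 enol triflate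
Product: 26 target CNP0194180.3, via alkenylchromium 24 (not isolated), via chromium alkoxide 25 (not isolated)
Conditions: CrCl2 (6 equiv), NiCl2 (10 mol%), Kishi oxazoline–sulfonamide ligand N-[2-(4-isopropyl-4,5-dihydro-1,3-oxazol-2-yl)-6-methylphenyl]methanesulfonamide (enantiomer matched to Si-face addition), Et3N, THF, 2 mM, rt; then silica gel
Reagents that add atoms: none
Why: Nozaki–Hiyama–Kishi macrocyclisation, in which zerovalent nickel inserts into the enol triflate, transmetalation gives the alkenyl species of trivalent chromium and its ligand-controlled 1,2-addition to the Si face of the (Z)-enal closes the ten-membered ring and sets C7 (R), after which the alkoxide, cis to the methyl ester, lactonises to the butenolide.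

**Compound list**
1 | m-xylene (1,3-dimethylbenzene) | Cc1cccc(C)c1 | starting material
2 | 1,5-dimethylcyclohexa-1,4-diene | CC1=CCC=C(C)C1 | intermediate
3 | (2-bromoethoxy)(tert-butyl)dimethylsilane | BrCCO[Si](C)(C)C(C)(C)C | starting material
4 | potassium 2,6-dimethylcyclohexa-2,5-dien-1-ide (pentadienyl anion, methyls on the nodal carbons) | [K+].CC1=CCC=C(C)[CH-]1 | intermediate
5 | tert-butyl[2-(2,6-dimethylcyclohexa-2,5-dien-1-yl)ethoxy]dimethylsilane (achiral, mirror-symmetric) | CC1=CCC=C(C)C1CCO[Si](C)(C)C(C)(C)C | intermediate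
6 | nerol, (2Z)-3,7-dimethylocta-2,6-dien-1-ol | CC(C)=CCC/C(C)=C\CO | starting material
7 | tert-butyl{[(2Z)-3,7-dimethylocta-2,6-dien-1-yl]oxy}dimethylsilane | CC(C)=CCC/C(C)=C\CO[Si](C)(C)C(C)(C)C | intermediate
8 | tert-butyl{[(2Z)-5-(3,3-dimethyloxiran-2-yl)-3-methylpent-2-en-1-yl]oxy}dimethylsilane (racemic oxirane) | CC1(C)OC1CC/C(C)=C\CO[Si](C)(C)C(C)(C)C | intermediate
9 | (4Z)-6-{[tert-butyl(dimethyl)silyl]oxy}-4-methylhex-4-enal | O=CCC/C(C)=C\CO[Si](C)(C)C(C)(C)C | intermediate
10 | [4-(2-{[tert-butyl(dimethyl)silyl]oxy}ethyl)-3,5-dimethylcyclohexa-2,5-dien-1-yl]lithium | [Li]C1C=C(C)C(CCO[Si](C)(C)C(C)(C)C)C(C)=C1 | intermediate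
11 | (cyclopentadienyl)[(4S,5S)-TADDOLato][4-(2-{[tert-butyl(dimethyl)silyl]oxy}ethyl)-3,5-dimethylcyclohexa-2,5-dien-1-yl]titanium | CC1(C)O[C@H]2[C@H](O1)C(c1ccccc1)(c1ccccc1)O[Ti](C3C=C(C)C(CCO[Si](C)(C)C(C)(C)C)C(C)=C3)(C3C=CC=C3)OC2(c1ccccc1)c1ccccc1 | intermediate
12 | (1S,4Z)-6-{[tert-butyl(dimethyl)silyl]oxy}-1-[(1R,6R)-6-(2-{[tert-butyl(dimethyl)silyl]oxy}ethyl)-1,5-dimethylcyclohexa-2,4-dien-1-yl]-4-methylhex-4-en-1-ol | O[C@@H](CC/C(C)=C\CO[Si](C)(C)C(C)(C)C)[C@]1(C)C=CC=C(C)[C@H]1CCO[Si](C)(C)C(C)(C)C | intermediate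
13 | epoxy alcohol: 12 with a C13–C14 oxirane cis to the carbinol chain and trans to the C1 methyl | O[C@@H](CC/C(C)=C\CO[Si](C)(C)C(C)(C)C)[C@]1(C)[C@@H]2O[C@@H]2C=C(C)[C@H]1CCO[Si](C)(C)C(C)(C)C | intermediate
14 | epoxy benzoate: C2 benzoate of 13 | O=C(O[C@@H](CC/C(C)=C\CO[Si](C)(C)C(C)(C)C)[C@]1(C)[C@@H]2O[C@@H]2C=C(C)[C@H]1CCO[Si](C)(C)C(C)(C)C)c1ccccc1 | intermediate
15 | alkoxysulfonium betaine: C13–O–S(+)Me2 trans to the C14 alkoxide | O=C(O[C@@H](CC/C(C)=C\CO[Si](C)(C)C(C)(C)C)[C@]1(C)[C@H]([O-])[C@@H](O[S+](C)C)C=C(C)[C@H]1CCO[Si](C)(C)C(C)(C)C)c1ccccc1 | intermediate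
16 | hydroxy enone: (1S,4Z)-6-{[tert-butyl(dimethyl)silyl]oxy}-1-[(1S,2S,6R)-6-(2-{[tert-butyl(dimethyl)silyl]oxy}ethyl)-2-hydroxy-1,5-dimethyl-3-oxocyclohex-4-en-1-yl]-4-methylhex-4-en-1-yl benzoate | O=C(O[C@@H](CC/C(C)=C\CO[Si](C)(C)C(C)(C)C)[C@]1(C)[C@H](O)C(=O)C=C(C)[C@H]1CCO[Si](C)(C)C(C)(C)C)c1ccccc1 | intermediate
17 | acetoxy enone: C14 acetate of 16 | O=C(O[C@@H](CC/C(C)=C\CO[Si](C)(C)C(C)(C)C)[C@]1(C)[C@H](OC(C)=O)C(=O)C=C(C)[C@H]1CCO[Si](C)(C)C(C)(C)C)c1ccccc1 | intermediate
18 | diol: 17 with both silyl ethers replaced by OH | O=C(O[C@@H](CC/C(C)=C\CO)[C@]1(C)[C@H](OC(C)=O)C(=O)C=C(C)[C@H]1CCO)c1ccccc1 | intermediate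
19 | dialdehyde: (1S,4Z)-1-[(1R,2S,6R)-2-acetoxy-1,5-dimethyl-3-oxo-6-(2-oxoethyl)cyclohex-4-en-1-yl]-4-methyl-6-oxohex-4-en-1-yl benzoate | O=C(O[C@@H](CC/C(C)=C\C=O)[C@]1(C)[C@H](OC(C)=O)C(=O)C=C(C)[C@H]1CC=O)c1ccccc1 | intermediate
20 | methyl 2-methyl-3-oxobutanoate | CC(=O)C(C)C(=O)OC | starting material
21 | methyl 2-diazopropanoate | CC(=[N+]=[N-])C(=O)OC | intermediate
22 | keto ester: 19 with the saturated CHO turned into C(=O)CH(CH3)CO2CH3 | O=C(O[C@@H](CC/C(C)=C\C=O)[C@]1(C)[C@H](OC(C)=O)C(=O)C=C(C)[C@H]1CC(=O)C(C)C(=O)OC)c1ccccc1 | intermediate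
23 | (Z)-enol triflate of 22 (OTf cis to CO2CH3) | O=C(O[C@@H](CC/C(C)=C\C=O)[C@]1(C)[C@H](OC(C)=O)C(=O)C=C(C)[C@H]1C/C(OS(=O)(=O)C(F)(F)F)=C(\C)C(=O)OC)c1ccccc1 | intermediate
24 | alkenylchromium dichloride: 23 with OTf replaced by CrCl2 | O=C(O[C@@H](CC/C(C)=C\C=O)[C@]1(C)[C@H](OC(C)=O)C(=O)C=C(C)[C@H]1C/C([Cr](Cl)Cl)=C(\C)C(=O)OC)c1ccccc1 | intermediate
25 | chromium alkoxide of the ten-membered (7R)-hydroxy ester (seco-lactone) | CC(=O)O[C@@H]1C(=O)C=C(C)[C@H]2C/C(=C(\C)C(=O)OC)[C@H](O[Cr](Cl)Cl)/C=C(/C)CC[C@H](OC(=O)c3ccccc3)[C@@]21C | intermediate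
26 | CNP0194180.3, (1R,2S,5Z,7R,10R,14S)-14-acetoxy-2-benzoyloxy-13-oxo briarane butenolide | CC(=O)O[C@@H]1C(=O)C=C(C)[C@H]2CC3=C(C)C(=O)O[C@@H]3/C=C(/C)CC[C@H](OC(=O)c3ccccc3)[C@@]21C | target

**Totals**
Total step count: 13. Longest linear sequence: 10 steps (1, 2, 5, 6, 7, 8, 9, 11, 12, 13; the nerol branch 3, 4, 5, … 13 is also 10).

**Three steps most likely to fail, with fallbacks**

Step 5 (desymmetrising allyltitanation). The risks are deprotonation at the tertiary C10–H, poor terminus selection, or sluggish addition at the methyl-bearing terminus. The fallback sets out from 5 and comes back at 12. Dienyllithium 10 is trapped with 2-isopropoxy-4,4,5,5-tetramethyl-1,3,2-dioxaborolane to give the isolable bis-allylic pinacol boronate F1. F1 is then added to aldehyde 9 in a chiral phosphoric acid-catalysed allylboration (TRIP-type acid, toluene, −30 °C). The same closed six-membered transition state gives the same relative configuration, but the enantiotopic termini are now distinguished by a Brønsted acid catalyst instead of a stoichiometric chiral metal. The uncatalysed thermal reaction gives racemic 12 for scouting the later steps.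

Step 8 (DMSO oxidative opening of the vinyl epoxide). The risks are hydride-shift rearrangement of the activated epoxide, attack at C11 and loss of a silyl ether. The fallback sets out from 14 and comes back at 16. The epoxide is hydrolysed by water at allylic C13 (dilute HClO4, THF–H2O, 0 °C) to the trans-diol F2. The allylic C13 alcohol alone is then oxidised with MnO2 (CH2Cl2, rt) to hydroxy enone 16, which is isolated and acetylated as in step 8 to reach 17.

Step 13 (Ni/Cr macrocyclisation and C7 configuration). The risks are oligomerisation, addition of the alkenylchromium to the C13 ketone, Z/E drift of the enal and the wrong C7 epimer. The fallback sets out from 5 (and uses 21) and comes back at 26. It moves the ring closure to the C5=C6 alkene and sets C7 before the ring exists: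
- Diene 5 is allylated under the step 5 conditions with 4-methylpent-4-enal F3 to give homoallylic alcohol F4.
- F4 is taken through the conditions of steps 6, 7 and 8 to epoxy alcohol F5, epoxy benzoate F6 and acetoxy enone F7.
- F7 is oxidatively desilylated as in step 9 to aldehyde F8, homologated with 21 as in step 11 to keto ester F9 and triflated as in step 12 to enol triflate F10.
- F10 is coupled intermolecularly with acrolein under the ligand-controlled Ni/Cr conditions of step 13, which gives the (7R)-vinyl butenolide F11 after lactonisation.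
- F11 is closed by ring-closing metathesis (second-generation Hoveyda–Grubbs catalyst, toluene, 80 °C, 1 mM), the ten-membered ring favouring the Z-trisubstituted alkene, to give 26.

**Further compounds**
F1 | step 5 | 2-[4-(2-{[tert-butyl(dimethyl)silyl]oxy}ethyl)-3,5-dimethylcyclohexa-2,5-dien-1-yl]-4,4,5,5-tetramethyl-1,3,2-dioxaborolane | CC1=CC(B2OC(C)(C)C(C)(C)O2)C=C(C)C1CCO[Si](C)(C)C(C)(C)C
F2 | step 8 | trans-diol: 14 with the oxirane opened to C14–OH (cis to the benzoate chain) and C13–OH (trans to it) | O=C(O[C@@H](CC/C(C)=C\CO[Si](C)(C)C(C)(C)C)[C@]1(C)[C@H](O)[C@@H](O)C=C(C)[C@H]1CCO[Si](C)(C)C(C)(C)C)c1ccccc1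
F3 | step 13 | 4-methylpent-4-enal | O=CCCC(C)=C
F4 | step 13 | (1S)-1-[(1R,6R)-6-(2-{[tert-butyl(dimethyl)silyl]oxy}ethyl)-1,5-dimethylcyclohexa-2,4-dien-1-yl]-4-methylpent-4-en-1-ol | O[C@@H](CCC(C)=C)[C@]1(C)C=CC=C(C)[C@H]1CCO[Si](C)(C)C(C)(C)C
F5 | step 13 | epoxy alcohol: F4 with a C13–C14 oxirane cis to the carbinol chain | O[C@@H](CCC(C)=C)[C@]1(C)[C@@H]2O[C@@H]2C=C(C)[C@H]1CCO[Si](C)(C)C(C)(C)C
F6 | step 13 | epoxy benzoate: C2 benzoate of F5 | O=C(O[C@@H](CCC(C)=C)[C@]1(C)[C@@H]2O[C@@H]2C=C(C)[C@H]1CCO[Si](C)(C)C(C)(C)C)c1ccccc1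
F7 | step 13 | (1S)-1-[(1R,2S,6R)-2-acetoxy-6-(2-{[tert-butyl(dimethyl)silyl]oxy}ethyl)-1,5-dimethyl-3-oxocyclohex-4-en-1-yl]-4-methylpent-4-en-1-yl benzoate | O=C(O[C@@H](CCC(C)=C)[C@]1(C)[C@H](OC(C)=O)C(=O)C=C(C)[C@H]1CCO[Si](C)(C)C(C)(C)C)c1ccccc1
F8 | step 13 | aldehyde: F7 with CH2CH2OTBS turned into CH2CHO | O=C(O[C@@H](CCC(C)=C)[C@]1(C)[C@H](OC(C)=O)C(=O)C=C(C)[C@H]1CC=O)c1ccccc1
F9 | step 13 | keto ester: F8 with CHO turned into C(=O)CH(CH3)CO2CH3 | O=C(O[C@@H](CCC(C)=C)[C@]1(C)[C@H](OC(C)=O)C(=O)C=C(C)[C@H]1CC(=O)C(C)C(=O)OC)c1ccccc1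
F10 | step 13 | (Z)-enol triflate of F9 | O=C(O[C@@H](CCC(C)=C)[C@]1(C)[C@H](OC(C)=O)C(=O)C=C(C)[C@H]1C/C(OS(=O)(=O)C(F)(F)F)=C(\C)C(=O)OC)c1ccccc1
F11 | step 13 | (7R)-vinyl butenolide: ring C10 bears CH2 attached to C4 of a (5R)-3-methyl-5-vinylfuran-2(5H)-one | O=C(O[C@@H](CCC(C)=C)[C@]1(C)[C@H](OC(C)=O)C(=O)C=C(C)[C@H]1CC1=C(C)C(=O)O[C@@H]1C=C)c1ccccc1
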